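## Retrosynthetic overview
1. The target comes from the (2S)-tris-MOM flavanone by acidic MOM solvolysis as the last step. C2 is fixed by a catalyst-controlled transfer-hydrogenation kinetic resolution of the C2-epimeric flavanone.
2. Ring C is the only ring made, since rings A and B are bought as arenes. It closes by oxa-Michael addition in a 2'-hydroxychalcone whose other ortho oxygen is blocked, so only the 6-substituted flavanone can form.
3. The key C–C bond is made by Claisen–Schmidt aldol condensation of the ring A methyl ketone with the ring B aldehyde.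
4. The ring A ketone comes from ortho-lithiation, acetaldehyde addition and oxidation of a lavandulyl phloroglucinol triether. The side-chain stereocentre comes from Evans prenylation of a 3-arylpropanoyl imide, whose acyl carbon then becomes the isopropenyl group (Weinreb amide, MeMgBr, Wittig).
5. The 3-arylpropanoic acid comes from Wittig olefination and hydrogenation of 2,4,6-trihydroxybenzaldehyde. It carries SEM on the 4-O (future ring oxygen) and MOM on the 2,6-O (future 5-OH and 7-OH).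

Abbreviations: OMOM = methoxymethoxy; OSEM = [2-(trimethylsilyl)ethoxy]methoxy; Lav = (2R)-5-methyl-2-(prop-1-en-2-yl)hex-4-en-1-yl.

Assumption: the remote side-chain stereocentre does not disturb catalyst control at C2, so the two C2 epimers of the protected flavanone respond to the chiral Ru catalyst like the enantiomers of a simple flavanone.

## Route

Step 1
Reactants: 1 2,4,6-trihydroxybenzaldehyde
Product: 2 2,6-dihydroxy-4-(OSEM)benzaldehyde
Conditions: SEMCl (1.0 equiv), iPr2NEt (1.1 equiv), DMF, −10 to 0 °C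
Reagents that add atoms: 2-(trimethylsilyl)ethoxymethyl chloride (SEMCl) C[Si](C)(C)CCOCCl
Why: Chemoselective Williamson-type O-alkylation, in which the 4-OH is the most acidic and least hindered hydroxyl and is never hydrogen-bonded to the formyl group, so one equivalent of SEMCl goes mainly there and a little bis-ether is removed by chromatography.

Step 2
Reactants: 2 2,6-dihydroxy-4-(OSEM)benzaldehyde
Product: 3 2,6-bis(OMOM)-4-(OSEM)benzaldehyde
Conditions: NaH (2.6 equiv), MOMCl (2.6 equiv), DMF, 0 °C to rt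
Reagents that add atoms: chloromethyl methyl ether (MOMCl) COCCl
Why: Exhaustive Williamson O-alkylation, in which full deprotonation breaks the hydrogen bonds so both ortho phenoxides are capped and the oxygen para to the formyl carbon stays the only differently protected one.

Step 3
Reactants: 3 2,6-bis(OMOM)-4-(OSEM)benzaldehyde; 4 ethyl (triphenylphosphoranylidene)acetate
Product: 5 ethyl (E)-3-[2,6-bis(OMOM)-4-(OSEM)phenyl]prop-2-enoate
Conditions: 4 (1.3 equiv), toluene, 90 °C
Reagents that add atoms: ethyl (triphenylphosphoranylidene)acetate (4) CCOC(=O)C=P(c1ccccc1)(c1ccccc1)c1ccccc1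
Why: Wittig olefination with a stabilised ylide needs no base, tolerates the hindered non-enolisable aldehyde and gives the E-cinnamate, whose geometry is irrelevant after the next step.

Step 4
Reactants: 5 ethyl (E)-3-[2,6-bis(OMOM)-4-(OSEM)phenyl]prop-2-enoate
Product: 6 ethyl 3-[2,6-bis(OMOM)-4-(OSEM)phenyl]propanoate
Conditions: H2 (1 atm), 10 % Pd/C, EtOAc, rt
Reagents that add atoms: none
Why: Heterogeneous catalytic hydrogenation saturates the conjugated C=C while the acetals, the silane and the ester are inert under neutral conditions.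

Step 5
Reactants: 6 ethyl 3-[2,6-bis(OMOM)-4-(OSEM)phenyl]propanoate
Product: 7 3-[2,6-bis(OMOM)-4-(OSEM)phenyl]propanoic acid
Conditions: LiOH (3 equiv), THF/MeOH/H2O, rt; then 1 M HCl to pH 4, 0 °C
Reagents that add atoms: lithium hydroxide [Li+].[OH-]
Why: Ester saponification (acyl–oxygen cleavage) is fully compatible with base-stable MOM and SEM acetals, and the brief cold acidification to pH 4 does not touch them.

Step 6
Reactants: 7 3-[2,6-bis(OMOM)-4-(OSEM)phenyl]propanoic acid; 8 (4R)-4-benzyl-1,3-oxazolidin-2-one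
Product: 10 (4R)-4-benzyl-3-{3-[2,6-bis(OMOM)-4-(OSEM)phenyl]propanoyl}-1,3-oxazolidin-2-one, via mixed pivalic anhydride 9 (not isolated)
Conditions: PivCl, Et3N, THF, −20 °C; then LiCl, 8, −20 °C to rt
Reagents that add atoms: (4R)-4-benzyl-1,3-oxazolidin-2-one (8) O=C1OC[C@@H](Cc2ccccc2)N1; pivaloyl chloride CC(C)(C)C(=O)Cl (atoms only in 9)
Why: N-acylation of the Evans auxiliary by the mixed-anhydride method, in which the LiCl/Et3N-activated oxazolidinone attacks the unhindered carbonyl of 9 rather than the pivaloyl one.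

Step 7
Reactants: 10 (4R)-4-benzyl-3-{3-[2,6-bis(OMOM)-4-(OSEM)phenyl]propanoyl}-1,3-oxazolidin-2-one; 11 prenyl bromide (1-bromo-3-methylbut-2-ene)
Product: 13 (4R)-4-benzyl-3-[(2R)-2-{[2,6-bis(OMOM)-4-(OSEM)phenyl]methyl}-5-methylhex-4-enoyl]-1,3-oxazolidin-2-one, via sodium Z-enolate 12 (not isolated)
Conditions: NaN(SiMe3)2 (1.1 equiv), THF, −78 °C; then 11 (3 equiv), −78 to −45 °C
Reagents that add atoms: prenyl bromide (11) CC(C)=CCBr; sodium bis(trimethylsilyl)amide C[Si](C)(C)[N-][Si](C)(C)C.[Na+] (Na only in 12)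
Why: Evans asymmetric alkylation, in which the chelated Z-enolate is shielded on one face by the 4-benzyl group, so the allylic bromide enters from the other face and the (4R)-auxiliary gives the 2R centre (dr at least 95:5, minor isomer removed by chromatography).

Step 8
Reactants: 13 (4R)-4-benzyl-3-[(2R)-2-{[2,6-bis(OMOM)-4-(OSEM)phenyl]methyl}-5-methylhex-4-enoyl]-1,3-oxazolidin-2-one
Product: 15 (2R)-2-{[2,6-bis(OMOM)-4-(OSEM)phenyl]methyl}-5-methylhex-4-enoic acid, via peroxy acid 14 (not isolated)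
Conditions: LiOH (2 equiv), 30 % H2O2 (5 equiv), THF/H2O 3:1, 0 °C; then aq Na2SO3; then 1 M HCl to pH 4, 0 °C
Reagents that add atoms: hydrogen peroxide OO
Why: Hydroperoxide-mediated imide cleavage, in which the weakly basic alpha-effect nucleophile attacks the exocyclic carbonyl without enolising the new stereocentre, the peroxy acid stays as its unreactive anion until sulfite reduces it, and the auxiliary is recovered.

Step 9
Reactants: 15 (2R)-2-{[2,6-bis(OMOM)-4-(OSEM)phenyl]methyl}-5-methylhex-4-enoic acid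
Product: 17 (2R)-2-{[2,6-bis(OMOM)-4-(OSEM)phenyl]methyl}-N-methoxy-N,5-dimethylhex-4-enamide, via acyl imidazolide 16 (not isolated)
Conditions: CDI (1.2 equiv), CH2Cl2, rt, 1 h; then MeONHMe·HCl (1.5 equiv), rt
Reagents that add atoms: N,O-dimethylhydroxylamine hydrochloride CNOC.Cl; 1,1'-carbonyldiimidazole O=C(n1ccnc1)n1ccnc1 (atoms only in 16)
Why: Amide coupling through an acyl imidazolide runs under near-neutral conditions that leave an alpha-alkyl stereocentre, the acetals and the alkene untouched.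

Step 10
Reactants: 17 (2R)-2-{[2,6-bis(OMOM)-4-(OSEM)phenyl]methyl}-N-methoxy-N,5-dimethylhex-4-enamide
Product: 19 (3R)-3-{[2,6-bis(OMOM)-4-(OSEM)phenyl]methyl}-6-methylhept-5-en-2-one, via tetrahedral magnesium adduct 18 (not isolated)
Conditions: MeMgBr (2 equiv), THF, 0 °C; quench cold H2O
Reagents that add atoms: methylmagnesium bromide C[Mg]Br
Why: Weinreb ketone synthesis, in which adduct 18 is held by N-methoxy chelation until the quench, so only one methyl group adds and the ketone never meets the basic reagent that could epimerise it.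

Step 11
Reactants: 19 (3R)-3-{[2,6-bis(OMOM)-4-(OSEM)phenyl]methyl}-6-methylhept-5-en-2-one
Product: 20 2-Lav-1,3-bis(OMOM)-5-(OSEM)benzene
Conditions: MePPh3Br (2.2 equiv), KN(SiMe3)2 (2.0 equiv), THF, 0 °C; then 19, 0 °C to rt
Reagents that add atoms: methyltriphenylphosphonium bromide C[P+](c1ccccc1)(c1ccccc1)c1ccccc1.[Br-]
Why: Wittig methylenation with the phosphonium salt in slight excess leaves no free amide base, and any competing enolisation occurs kinetically at the methyl side, so the tertiary alpha centre keeps its R configuration while the acetyl group becomes the isopropenyl group.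

Step 12
Reactants: 20 2-Lav-1,3-bis(OMOM)-5-(OSEM)benzene; 21 acetaldehyde
Product: 23 1-[2,4-bis(OMOM)-3-Lav-6-(OSEM)phenyl]ethan-1-ol (both carbinol epimers), via aryllithium 22 (not isolated)
Conditions: n-BuLi (1.2 equiv), THF, 0 °C, 1 h; then 21 (3 equiv), −78 °C; quench H2O
Reagents that add atoms: acetaldehyde (21) CC=O; n-butyllithium [Li]CCCC (Li only in 22)
Why: Directed ortho-metalation followed by 1,2-addition, in which the two remaining ring C–H positions are equivalent and each is flanked by two chelating acetal oxygens, so lithiation there far outruns allylic deprotonation and the new carbinol centre is erased in the next step.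

Step 13
Reactants: 23 1-[2,4-bis(OMOM)-3-Lav-6-(OSEM)phenyl]ethan-1-ol
Product: 24 1-[2,4-bis(OMOM)-3-Lav-6-(OSEM)phenyl]ethan-1-one
Conditions: DMP (1.3 equiv), CH2Cl2, 0 °C to rt
Reagents that add atoms: none
Why: Dess–Martin oxidation converts the hindered benzylic alcohol into the aryl methyl ketone without affecting alkenes, acetals or the remote stereocentre.

Step 14
Reactants: 24 1-[2,4-bis(OMOM)-3-Lav-6-(OSEM)phenyl]ethan-1-one
Product: 25 1-[6-hydroxy-2,4-bis(OMOM)-3-Lav-phenyl]ethan-1-one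
Conditions: n-Bu4NF (3 equiv), THF, 60 °C; then H2O
Reagents that add atoms: none
Why: Fluoride-induced SEM fragmentation (attack at silicon, loss of ethene and formaldehyde) is helped by the good ortho-acyl phenoxide leaving group and leaves the silicon-free MOM ethers intact, so only the oxygen para to the side chain is freed.

Step 15
Reactants: 26 2,4-dihydroxybenzaldehyde
Product: 27 2-hydroxy-4-(OMOM)benzaldehyde
Conditions: MOMCl (1.1 equiv), K2CO3, acetone, 0 °C to rt
Reagents that add atoms: chloromethyl methyl ether (MOMCl) COCCl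
Why: Chemoselective Williamson etherification, in which the 2-OH is hydrogen-bonded to the aldehyde and only the more acidic free 4-OH is alkylated.

Step 16
Reactants: 27 2-hydroxy-4-(OMOM)benzaldehyde
Product: 28 2-methoxy-4-(OMOM)benzaldehyde
Conditions: MeI (1.5 equiv), K2CO3, DMF, rt
Reagents that add atoms: iodomethane CI
Why: Williamson methylation in a polar aprotic solvent alkylates the remaining chelated phenol cleanly.

Step 17
Reactants: 25 1-[6-hydroxy-2,4-bis(OMOM)-3-Lav-phenyl]ethan-1-one; 28 2-methoxy-4-(OMOM)benzaldehyde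
Product: 30 (E)-1-[6-hydroxy-2,4-bis(OMOM)-3-Lav-phenyl]-3-[2-methoxy-4-(OMOM)phenyl]prop-2-en-1-one, via aldol adduct 29 (not isolated)
Conditions: 50 % aq KOH (excess), EtOH, rt, 48 h; then 1 M HCl to pH 6, 0 °C
Reagents that add atoms: none
Why: Claisen–Schmidt crossed aldol condensation, in which only ketone 25 can enolise and only aldehyde 28 is a competent acceptor, adduct 29 loses water by E1cB to the conjugated E-chalcone, and the non-acidic side-chain stereocentre is untouched by hydroxide.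

Step 18
Reactants: 30 (E)-1-[6-hydroxy-2,4-bis(OMOM)-3-Lav-phenyl]-3-[2-methoxy-4-(OMOM)phenyl]prop-2-en-1-one
Product: 31 (2RS)-6-Lav-2-[2-methoxy-4-(OMOM)phenyl]-5,7-bis(OMOM)chroman-4-one (about 1:1 at C2)
Conditions: NaOAc (10 equiv), EtOH, reflux, 36 h (recovered 30 recycled)
Reagents that add atoms: none
Why: Intramolecular oxa-Michael (6-endo-trig) cyclisation, in which the only free phenol is the one next to the ring C–H, so ring C can close only to the 6-Lav isomer, while the remote stereocentre gives no facial bias and both C2 epimers form.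

Step 19
Reactants: 31 (2RS)-6-Lav-2-[2-methoxy-4-(OMOM)phenyl]-5,7-bis(OMOM)chroman-4-one
Product: 32 (2S)-6-Lav-2-[2-methoxy-4-(OMOM)phenyl]-5,7-bis(OMOM)chroman-4-one
Conditions: RuCl[(R,R)-TsDPEN](p-cymene) (2 mol %), HCO2H/Et3N 5:2, EtOAc, 25 °C, stopped at 52–55 % conversion; chromatography
Reagents that add atoms: none
Why: Noyori–Ikariya asymmetric transfer hydrogenation run as a kinetic resolution, in which the (R,R)-catalyst makes 4R carbinols and that hydride trajectory coincides with the easy cis-forming face only in the 2R epimer, so the 2R epimer is reduced to the polar cis-flavan-4-ol and the unreacted 2S ketone is recovered stereopure (at most 50 %) with the alkenes untouched.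

Step 20
Reactants: 32 (2S)-6-Lav-2-[2-methoxy-4-(OMOM)phenyl]-5,7-bis(OMOM)chroman-4-one
Product: 33 (2S)-5,7-dihydroxy-2-(4-hydroxy-2-methoxyphenyl)-6-[(2R)-5-methyl-2-(prop-1-en-2-yl)hex-4-en-1-yl]-2,3-dihydro-4H-chromen-4-one
Conditions: conc. HCl (cat.), MeOH, 45 °C, about 2 h; work-up kept at pH 6 or below
Reagents that add atoms: none
Why: Acid-catalysed acetal solvolysis removes the three phenolic MOM groups faster than the alkenes are protonated, and because ring C opens only by base-induced retro-oxa-Michael reaction, the 2S centre survives acidic methanol.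

## Compound list
1 | 2,4,6-trihydroxybenzaldehyde | O=Cc1c(O)cc(O)cc1O | starting material
2 | 2,6-dihydroxy-4-(OSEM)benzaldehyde | O=Cc1c(O)cc(OCOCC[Si](C)(C)C)cc1O | intermediate
3 | 2,6-bis(OMOM)-4-(OSEM)benzaldehyde | O=Cc1c(OCOC)cc(OCOCC[Si](C)(C)C)cc1OCOC | intermediate
4 | ethyl (triphenylphosphoranylidene)acetate | CCOC(=O)C=P(c1ccccc1)(c1ccccc1)c1ccccc1 | starting material
5 | ethyl (E)-3-[2,6-bis(OMOM)-4-(OSEM)phenyl]prop-2-enoate | CCOC(=O)/C=C/c1c(OCOC)cc(OCOCC[Si](C)(C)C)cc1OCOC | intermediate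
6 | ethyl 3-[2,6-bis(OMOM)-4-(OSEM)phenyl]propanoate | CCOC(=O)CCc1c(OCOC)cc(OCOCC[Si](C)(C)C)cc1OCOC | intermediate
7 | 3-[2,6-bis(OMOM)-4-(OSEM)phenyl]propanoic acid | OC(=O)CCc1c(OCOC)cc(OCOCC[Si](C)(C)C)cc1OCOC | intermediate
8 | (4R)-4-benzyl-1,3-oxazolidin-2-one | O=C1OC[C@@H](Cc2ccccc2)N1 | starting material
9 | mixed anhydride of 7 and pivalic acid (not isolated) | CC(C)(C)C(=O)OC(=O)CCc1c(OCOC)cc(OCOCC[Si](C)(C)C)cc1OCOC | intermediate
10 | (4R)-4-benzyl-3-{3-[2,6-bis(OMOM)-4-(OSEM)phenyl]propanoyl}-1,3-oxazolidin-2-one | O=C1OC[C@@H](Cc2ccccc2)N1C(=O)CCc1c(OCOC)cc(OCOCC[Si](C)(C)C)cc1OCOC | intermediate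
11 | prenyl bromide (1-bromo-3-methylbut-2-ene) | CC(C)=CCBr | starting material
12 | sodium Z-enolate of 10 (not isolated) | [Na+].[O-]/C(=C\Cc1c(OCOC)cc(OCOCC[Si](C)(C)C)cc1OCOC)N1C(=O)OC[C@H]1Cc1ccccc1 | intermediate
13 | (4R)-4-benzyl-3-[(2R)-2-{[2,6-bis(OMOM)-4-(OSEM)phenyl]methyl}-5-methylhex-4-enoyl]-1,3-oxazolidin-2-one | O=C1OC[C@@H](Cc2ccccc2)N1C(=O)[C@H](CC=C(C)C)Cc1c(OCOC)cc(OCOCC[Si](C)(C)C)cc1OCOC | intermediate
14 | (2R)-2-{[2,6-bis(OMOM)-4-(OSEM)phenyl]methyl}-5-methylhex-4-eneperoxoic acid (not isolated) | OOC(=O)[C@H](CC=C(C)C)Cc1c(OCOC)cc(OCOCC[Si](C)(C)C)cc1OCOC | intermediate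
15 | (2R)-2-{[2,6-bis(OMOM)-4-(OSEM)phenyl]methyl}-5-methylhex-4-enoic acid | OC(=O)[C@H](CC=C(C)C)Cc1c(OCOC)cc(OCOCC[Si](C)(C)C)cc1OCOC | intermediate
16 | acyl imidazolide of 15 (not isolated) | O=C(n1ccnc1)[C@H](CC=C(C)C)Cc1c(OCOC)cc(OCOCC[Si](C)(C)C)cc1OCOC | intermediate
17 | (2R)-2-{[2,6-bis(OMOM)-4-(OSEM)phenyl]methyl}-N-methoxy-N,5-dimethylhex-4-enamide | CON(C)C(=O)[C@H](CC=C(C)C)Cc1c(OCOC)cc(OCOCC[Si](C)(C)C)cc1OCOC | intermediate
18 | tetrahedral bromomagnesium adduct of 17 and MeMgBr (not isolated) | CON(C)C(C)(O[Mg]Br)[C@H](CC=C(C)C)Cc1c(OCOC)cc(OCOCC[Si](C)(C)C)cc1OCOC | intermediate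
19 | (3R)-3-{[2,6-bis(OMOM)-4-(OSEM)phenyl]methyl}-6-methylhept-5-en-2-one | CC(=O)[C@H](CC=C(C)C)Cc1c(OCOC)cc(OCOCC[Si](C)(C)C)cc1OCOC | intermediate
20 | 2-Lav-1,3-bis(OMOM)-5-(OSEM)benzene | C=C(C)[C@H](CC=C(C)C)Cc1c(OCOC)cc(OCOCC[Si](C)(C)C)cc1OCOC | intermediate
21 | acetaldehyde | CC=O | starting material
22 | 4-lithio derivative of 20 (not isolated) | C=C(C)[C@H](CC=C(C)C)Cc1c(OCOC)cc(OCOCC[Si](C)(C)C)c([Li])c1OCOC | intermediate
23 | 1-[2,4-bis(OMOM)-3-Lav-6-(OSEM)phenyl]ethan-1-ol (carbinol epimers) | C=C(C)[C@H](CC=C(C)C)Cc1c(OCOC)cc(OCOCC[Si](C)(C)C)c(C(C)O)c1OCOC | intermediate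
24 | 1-[2,4-bis(OMOM)-3-Lav-6-(OSEM)phenyl]ethan-1-one | C=C(C)[C@H](CC=C(C)C)Cc1c(OCOC)cc(OCOCC[Si](C)(C)C)c(C(C)=O)c1OCOC | intermediate
25 | 1-[6-hydroxy-2,4-bis(OMOM)-3-Lav-phenyl]ethan-1-one | C=C(C)[C@H](CC=C(C)C)Cc1c(OCOC)cc(O)c(C(C)=O)c1OCOC | intermediate
26 | 2,4-dihydroxybenzaldehyde | O=Cc1ccc(O)cc1O | starting material
27 | 2-hydroxy-4-(OMOM)benzaldehyde | O=Cc1ccc(OCOC)cc1O | intermediate
28 | 2-methoxy-4-(OMOM)benzaldehyde | O=Cc1ccc(OCOC)cc1OC | intermediate
29 | 3-hydroxy-1-[6-hydroxy-2,4-bis(OMOM)-3-Lav-phenyl]-3-[2-methoxy-4-(OMOM)phenyl]propan-1-one (not isolated, carbinol epimers) | C=C(C)[C@H](CC=C(C)C)Cc1c(OCOC)cc(O)c(C(=O)CC(O)c2ccc(OCOC)cc2OC)c1OCOC | intermediate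
30 | (E)-1-[6-hydroxy-2,4-bis(OMOM)-3-Lav-phenyl]-3-[2-methoxy-4-(OMOM)phenyl]prop-2-en-1-one | C=C(C)[C@H](CC=C(C)C)Cc1c(OCOC)cc(O)c(C(=O)/C=C/c2ccc(OCOC)cc2OC)c1OCOC | intermediate
31 | (2RS)-6-Lav-2-[2-methoxy-4-(OMOM)phenyl]-5,7-bis(OMOM)chroman-4-one | C=C(C)[C@H](CC=C(C)C)Cc1c(OCOC)cc2c(c1OCOC)C(=O)CC(c1ccc(OCOC)cc1OC)O2 | intermediate
32 | (2S)-6-Lav-2-[2-methoxy-4-(OMOM)phenyl]-5,7-bis(OMOM)chroman-4-one | C=C(C)[C@H](CC=C(C)C)Cc1c(OCOC)cc2c(c1OCOC)C(=O)C[C@@H](c1ccc(OCOC)cc1OC)O2 | intermediate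
33 | (2S)-5,7-dihydroxy-2-(4-hydroxy-2-methoxyphenyl)-6-[(2R)-5-methyl-2-(prop-1-en-2-yl)hex-4-en-1-yl]-2,3-dihydro-4H-chromen-4-one | C=C(C)[C@H](CC=C(C)C)Cc1c(O)cc2c(c1O)C(=O)C[C@@H](c1ccc(O)cc1OC)O2 | target

## Step count and risks
Total steps: 20. The longest linear sequence is 18 steps (steps 1–14 and 17–20). Steps 15–16 make the ring B aldehyde in parallel.

**Step 19** is the most exposed step. The C4 carbonyl of 31 is flanked by the 5-OMOM group, which the C6 chain pushes toward it, so hydride transfer may be too slow or too unselective. The fallback sets out from 31 and separates the two C2 epimers physically. This is done by preparative HPLC on an amylose tris(3,5-dimethylphenylcarbamate) phase (heptane/iPrOH). One fraction is 32, where the route is rejoined. The other fraction, (2R)-6-Lav-2-[2-methoxy-4-(OMOM)phenyl]-5,7-bis(OMOM)chroman-4-one F1, is turned back into 31 with NaOAc in hot EtOH.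

**Step 20** comes second. Once freed, the 5-OH and 7-OH flank the lavandulyl chain, and protic acid could add them across the isopropenyl or prenyl double bond to give chromans. The fallback sets out from 32 and avoids Brønsted acid altogether. TMSOTf and 2,2'-bipyridyl in MeCN at 0 °C exchange each aryl MOM group for silicon. This gives (2S)-6-Lav-2-[2-methoxy-4-(trimethylsilyloxy)phenyl]-5,7-bis(trimethylsilyloxy)chroman-4-one F2. Water at room temperature hydrolyses it, coming back to the route at 33.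

**Step 12** comes third. The hindered aryllithium may deprotonate acetaldehyde, or n-BuLi may attack allylic positions of the chain. The fallback sets out from 20 and uses phenol-directed chemistry instead of lithiation.
- n-Bu4NF in THF/DMPU at 80 °C removes the SEM group first to give 3,5-bis(OMOM)-4-Lav-phenol F3.
- MgCl2, Et3N and paraformaldehyde in refluxing MeCN formylate ortho to the free OH (both ortho sites are equivalent) to give 6-hydroxy-2,4-bis(OMOM)-3-Lav-benzaldehyde F4.
- MeMgBr (2.2 equiv, THF, 0 °C) gives 1-[6-hydroxy-2,4-bis(OMOM)-3-Lav-phenyl]ethan-1-ol F5.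
- MnO2 in CH2Cl2 oxidises the benzylic alcohol, coming back to the route at 25, so steps 13 and 14 are no longer needed.

## Further compounds
F1 | step 19 | (2R)-6-Lav-2-[2-methoxy-4-(OMOM)phenyl]-5,7-bis(OMOM)chroman-4-one | C=C(C)[C@H](CC=C(C)C)Cc1c(OCOC)cc2c(c1OCOC)C(=O)C[C@H](c1ccc(OCOC)cc1OC)O2
F2 | step 20 | (2S)-6-Lav-2-[2-methoxy-4-(trimethylsilyloxy)phenyl]-5,7-bis(trimethylsilyloxy)chroman-4-one | C=C(C)[C@H](CC=C(C)C)Cc1c(O[Si](C)(C)C)cc2c(c1O[Si](C)(C)C)C(=O)C[C@@H](c1ccc(O[Si](C)(C)C)cc1OC)O2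
F3 | step 12 | 3,5-bis(OMOM)-4-Lav-phenol | C=C(C)[C@H](CC=C(C)C)Cc1c(OCOC)cc(O)cc1OCOC
F4 | step 12 | 6-hydroxy-2,4-bis(OMOM)-3-Lav-benzaldehyde | C=C(C)[C@H](CC=C(C)C)Cc1c(OCOC)cc(O)c(C=O)c1OCOC
F5 | step 12 | 1-[6-hydroxy-2,4-bis(OMOM)-3-Lav-phenyl]ethan-1-ol (carbinol epimers) | C=C(C)[C@H](CC=C(C)C)Cc1c(OCOC)cc(O)c(C(C)O)c1OCOC
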